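**Plan**
1. Locants: C1 is the acyloxy carbinol on ring A (the 2,4-disubstituted oxazole), C2 to C5 follow the chain, and C6 is the methyl. Ring B is the 5-substituted oxazole.
2. Cuts, in order: the C1 ester C–O bond; the C3–O and C4–O bonds (back to an E C3=C4 alkene); C1–C2 and C4–C5 together; finally ring A (back to a serine amide of the ring B acetic acid).
3. Enabling feature: the carbinols C1 (on ring A) and C5 (carrying methyl C6) are 1,5-anti and lie exactly three carbons apart (C2, C3, C4). An allene-derived diboron C3 unit therefore fits between the ring A aldehyde and acetaldehyde.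
4. Forward order: ring A is closed on the ring B side chain and taken to the aldehyde. C4–C5 and then C1–C2 are made in one flask. C1 is acylated, C3=C4 is epoxidised, C4 is inverted by oxygen delivery from C5, and the masks are removed.
5. Stereochemistry: C5 comes from the isopinocampheyl groups of the borane and C1 by relay through the transient C4–B centre. C3 comes from the matched tartrate epoxidation directed by C5–OH, and C4 from SN2 opening of that epoxide.

Key step: step 6

Assumption: the sense of induction of the pinene-derived borane, the tartrate catalyst and the isothiourea catalyst is taken from their known behaviour with simple aldehydes and carbinols of the same substitution pattern; compounds 1, 2, 7, 11, 13 and 18 and all unnumbered reagents are treated as purchasable.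

Step 1
Reactants: 1 2-(1,3-oxazol-5-yl)acetic acid; 2 L-serine methyl ester hydrochloride
Product: 3 methyl N-[2-(1,3-oxazol-5-yl)acetyl]-L-serinate
Conditions: EDC·HCl, HOBt, N-methylmorpholine, CH2Cl2/DMF, 0 °C to rt
Reagents that add atoms: none
Why: Carbodiimide/HOBt amide coupling acylates the amine far faster than the primary hydroxyl, and the serine stereocentre it carries along is erased in step 2.

Step 2
Reactants: 3 methyl N-[2-(1,3-oxazol-5-yl)acetyl]-L-serinate
Product: 5 methyl 2-(1,3-oxazol-5-ylmethyl)-1,3-oxazole-4-carboxylate, via oxazoline 4 (not isolated)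
Conditions: (MeOCH2CH2)2NSF3, CH2Cl2, −20 °C; then BrCCl3, DBU, 0 °C to rt
Reagents that add atoms: none
Why: Cyclodehydration of the beta-hydroxy amide with an aminosulfur trifluoride gives oxazoline 4, which BrCCl3/DBU dehydrogenates in the same flask by bromination at C4-H (the most acidic position, next to the ester) and loss of HBr to close aromatic ring A.

Step 3
Reactants: 5 methyl 2-(1,3-oxazol-5-ylmethyl)-1,3-oxazole-4-carboxylate
Product: 6 2-(1,3-oxazol-5-ylmethyl)-1,3-oxazole-4-carbaldehyde
Conditions: iBu2AlH (toluene), CH2Cl2, −78 °C; MeOH, aq potassium sodium tartrate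
Reagents that add atoms: none
Why: Partial ester reduction with iBu2AlH at low temperature stops at the aluminium hemiacetal, which the neighbouring ring A nitrogen helps to hold, so that the aldehyde appears only on work-up.

Step 4
Reactants: 7 propargyl bromide
Product: 10 2-(propa-1,2-dienyl)-5,5-dimethyl-1,3,2-dioxaborinane, via allenylmagnesium bromide 8 (not isolated), via allenylboronic acid 9 (not isolated)
Conditions: Mg, HgCl2 (cat), Et2O, 0 °C; B(OMe)3, Et2O, −78 °C; 2 M HCl; 2,2-dimethylpropane-1,3-diol, MgSO4, Et2O, rt; distil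
Reagents that add atoms: trimethyl borate, COB(OC)OC; 2,2-dimethylpropane-1,3-diol, OCC(C)(C)CO
Why: Borylation of a Grignard reagent followed by boronic acid esterification: the allenyl/propargyl magnesium species is trapped by B(OMe)3 as the allenylboron compound, and condensation with the 1,3-diol over a drying agent gives a distillable six-membered boronate.

Step 5
Reactants: 11 (1S,5S)-(−)-alpha-pinene
Product: 12 bis(isopinocampheyl)borane of the (−)-alpha-pinene series, (lIpc)2BH
Conditions: BH3·SMe2, THF, 0 °C; excess 11, 0 °C, 3 d; collect crystals under Ar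
Reagents that add atoms: borane–dimethyl sulfide, [BH3-][S+](C)C
Why: Alkene hydroboration stops at the hindered dialkylborane, boron adding to the less substituted alkene carbon on the face away from the gem-dimethyl bridge, and ageing the slurry with excess pinene upgrades the enantiomeric purity of the crystalline reagent.

Step 6
Reactants: 10 2-(propa-1,2-dienyl)-5,5-dimethyl-1,3,2-dioxaborinane; 12 (lIpc)2BH; 13 acetaldehyde; 6 2-(1,3-oxazol-5-ylmethyl)-1,3-oxazole-4-carbaldehyde
Product: 17 (1R,3E,5S)-1-[2-(1,3-oxazol-5-ylmethyl)-1,3-oxazol-4-yl]hex-3-ene-1,5-diol, via allylborane 14 (not isolated), via allylboronate 15 (not isolated), via boron ester 16 (not isolated)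
Conditions: 12 + 10, Et2O, 0 °C, 2 h; 13 (0.95 equiv), −78 °C, 2 h; 6 (0.8 equiv) in THF, −78 °C to rt, 24 h; aq NaHCO3, 30% H2O2, 0 °C to rt
Reagents that add atoms: none
Why: Borane 12 hydroborates the unsubstituted C=C of allene 10 with boron going to the terminal carbon, which gives the E gamma-boryl allylborane 14 whose trialkylborane end alone reacts at −78 °C. A first chair transition state joins the boronate-bearing carbon (C4) to acetaldehyde; the isopinocampheyl groups of the (−)-alpha-pinene series pick the aldehyde face that makes C5 S, and the E geometry of 14 places the new C4–B bond anti to the C5 oxygen in 15. On warming, 15 adds to aldehyde 6 through a second chair in which the C4 substituent lies equatorial, as the slim neopentyl glycol ester permits, so the C4–B centre is traded for C1 (R), the C1–C2 bond forms and the alkene ends up E between C3 and C4. The closest known reaction type is the one-pot double allylboration of two different aldehydes with a gamma-boryl allylborane to (E)-1,5-anti-ene-diols, and no ring is closed. The step needs each aldehyde to meet only its own boron centre, which the large reactivity gap between allylborane and allylboronate, the sequential addition with acetaldehyde in slight deficit, and the unhindered electron-poor formyl group on ring A should secure. Buffered peroxide work-up then cleaves the B–O and B–C bonds of 16 and leaves both oxazoles and the alkene intact.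

Step 7
Reactants: 17 (1R,3E,5S)-1-[2-(1,3-oxazol-5-ylmethyl)-1,3-oxazol-4-yl]hex-3-ene-1,5-diol; 18 13-methyltetradecanoic acid
Product: 20 (1R,3E,5S)-5-hydroxy-1-[2-(1,3-oxazol-5-ylmethyl)-1,3-oxazol-4-yl]hex-3-en-1-yl 13-methyltetradecanoate, via mixed anhydride 19 (not isolated)
Conditions: 18 (1.1 equiv), (tBuCO)2O, iPr2NEt, (R)-benzotetramisole [(R)-2-phenyl-2,3-dihydroimidazo[2,1-b][1,3]benzothiazole] (5 mol %), CH2Cl2, rt
Reagents that add atoms: none
Why: Shiina-type esterification through the mixed pivalic anhydride under chiral isothiourea acyl-transfer catalysis favours carbinols that carry a (hetero)aryl group and have the R sense shown by C1, whereas C5–OH is a weaker and stereochemically mismatched alkenyl carbinol, so the acyl group should go to C1 with no change at either stereocentre.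

Step 8
Reactants: 20 (1R,3E,5S)-5-hydroxy-1-[2-(1,3-oxazol-5-ylmethyl)-1,3-oxazol-4-yl]hex-3-en-1-yl 13-methyltetradecanoate
Product: 21 (1R)-2-{(2S,3S)-3-[(1S)-1-hydroxyethyl]oxiran-2-yl}-1-[2-(1,3-oxazol-5-ylmethyl)-1,3-oxazol-4-yl]ethyl 13-methyltetradecanoate
Conditions: Ti(OiPr)4 (0.4 equiv), diisopropyl L-(+)-tartrate (0.5 equiv), tBuOOH (decane), 4 Å MS, CH2Cl2, −20 °C
Reagents that add atoms: tert-butyl hydroperoxide, CC(C)(C)OO
Why: Sharpless asymmetric epoxidation in its matched sense, because an S-configured E allylic alcohol is the fast-reacting partner of the L-(+)-tartrate catalyst and takes oxygen on the face that gives the anti (erythro) epoxy alcohol, which sets C3 (S) for good and C4 (S) provisionally.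

Step 9
Reactants: 21 (1R)-2-{(2S,3S)-3-[(1S)-1-hydroxyethyl]oxiran-2-yl}-1-[2-(1,3-oxazol-5-ylmethyl)-1,3-oxazol-4-yl]ethyl 13-methyltetradecanoate
Product: 22 (1R)-1-[2-(1,3-oxazol-5-ylmethyl)-1,3-oxazol-4-yl]-2-{(2S,3S)-3-[(1S)-1-(phenylcarbamoyloxy)ethyl]oxiran-2-yl}ethyl 13-methyltetradecanoate
Conditions: PhNCO, pyridine, CH2Cl2, rt
Reagents that add atoms: phenyl isocyanate, O=C=Nc1ccccc1
Why: Urethane formation by addition of the only free hydroxyl to an isocyanate runs under nearly neutral conditions that spare epoxide, ester and both oxazoles.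

Step 10
Reactants: 22 (1R)-1-[2-(1,3-oxazol-5-ylmethyl)-1,3-oxazol-4-yl]-2-{(2S,3S)-3-[(1S)-1-(phenylcarbamoyloxy)ethyl]oxiran-2-yl}ethyl 13-methyltetradecanoate
Product: 24 (1R,3S)-3-hydroxy-3-[(4S,5S)-5-methyl-2-oxo-1,3-dioxolan-4-yl]-1-[2-(1,3-oxazol-5-ylmethyl)-1,3-oxazol-4-yl]propyl 13-methyltetradecanoate, via iminocarbonate 23 (not isolated)
Conditions: BF3·OEt2 (3 equiv), Et2O/CH2Cl2, −20 °C; then 1 M H2SO4, THF, 0 °C to rt; NaHCO3
Reagents that add atoms: water, O
Why: Lewis acid-promoted neighbouring-group opening of a 2,3-epoxy alcohol urethane, in which the carbamate carbonyl oxygen (a better nucleophile than the remote ester carbonyl) attacks C4 in 5-exo fashion with inversion to give the C4 configuration of the target and free C3–OH with retention, after which dilute acid hydrolyses iminocarbonate 23 to the trans cyclic carbonate.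

Step 11
Reactants: 24 (1R,3S)-3-hydroxy-3-[(4S,5S)-5-methyl-2-oxo-1,3-dioxolan-4-yl]-1-[2-(1,3-oxazol-5-ylmethyl)-1,3-oxazol-4-yl]propyl 13-methyltetradecanoate
Product: 25 (1R,3S)-3-(tert-butyldimethylsilyloxy)-3-[(4R,5S)-5-methyl-2-oxo-1,3-dioxolan-4-yl]-1-[2-(1,3-oxazol-5-ylmethyl)-1,3-oxazol-4-yl]propyl 13-methyltetradecanoate
Conditions: TBSOTf, 2,6-lutidine, CH2Cl2, −20 to 0 °C
Reagents that add atoms: tert-butyldimethylsilyl triflate, CC(C)(C)[Si](C)(C)OS(=O)(=O)C(F)(F)F
Why: Silyl ether formation with a silyl triflate and a hindered pyridine covers the crowded C3–OH, so that no alkoxide can sit 1,3 to the C1 ester in the next step (the changed C4 descriptor reflects ligand ranking only).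

Step 12
Reactants: 25 (1R,3S)-3-(tert-butyldimethylsilyloxy)-3-[(4R,5S)-5-methyl-2-oxo-1,3-dioxolan-4-yl]-1-[2-(1,3-oxazol-5-ylmethyl)-1,3-oxazol-4-yl]propyl 13-methyltetradecanoate
Product: 26 (1R,3S,4R,5S)-3-(tert-butyldimethylsilyloxy)-4,5-dihydroxy-1-[2-(1,3-oxazol-5-ylmethyl)-1,3-oxazol-4-yl]hexyl 13-methyltetradecanoate
Conditions: LiOH (2.2 equiv), THF/H2O (4:1), 0 °C, short contact; pH 7 buffer
Reagents that add atoms: none
Why: Saponification of a strained five-membered cyclic carbonate needs a single hydroxide attack followed by irreversible loss of carbonate and should be much faster than attack on the hindered secondary alkanoate, while the C3 silyl ether blocks the 1,3-acyl shift.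

Step 13
Reactants: 26 (1R,3S,4R,5S)-3-(tert-butyldimethylsilyloxy)-4,5-dihydroxy-1-[2-(1,3-oxazol-5-ylmethyl)-1,3-oxazol-4-yl]hexyl 13-methyltetradecanoate
Product: 27 (1R,3S,4R,5S)-3,4,5-trihydroxy-1-[2-(1,3-oxazol-5-ylmethyl)-1,3-oxazol-4-yl]hexyl 13-methyltetradecanoate
Conditions: HF·pyridine, pyridine, THF, 0 °C to rt
Reagents that add atoms: none
Why: Fluoride-mediated desilylation in a buffered, mildly acidic medium cleaves the Si–O bond without hydrolysing or moving the ester and touches no stereocentre.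

**Compound list**
1 | 2-(1,3-oxazol-5-yl)acetic acid | OC(=O)Cc1cnco1 | starting material
2 | L-serine methyl ester hydrochloride | Cl.N[C@@H](CO)C(=O)OC | starting material
3 | methyl N-[2-(1,3-oxazol-5-yl)acetyl]-L-serinate | O=C(Cc1cnco1)N[C@@H](CO)C(=O)OC | intermediate
4 | methyl (4S)-2-(1,3-oxazol-5-ylmethyl)-4,5-dihydro-1,3-oxazole-4-carboxylate | COC(=O)[C@@H]1COC(Cc2cnco2)=N1 | intermediate
5 | methyl 2-(1,3-oxazol-5-ylmethyl)-1,3-oxazole-4-carboxylate | COC(=O)c1coc(Cc2cnco2)n1 | intermediate
6 | 2-(1,3-oxazol-5-ylmethyl)-1,3-oxazole-4-carbaldehyde | O=Cc1coc(Cc2cnco2)n1 | intermediate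
7 | propargyl bromide | C#CCBr | starting material
8 | allenylmagnesium bromide | C=C=C[Mg]Br | intermediate
9 | allenylboronic acid | C=C=CB(O)O | intermediate
10 | 2-(propa-1,2-dienyl)-5,5-dimethyl-1,3,2-dioxaborinane | C=C=CB1OCC(C)(C)CO1 | intermediate
11 | (1S,5S)-(−)-alpha-pinene | CC1=CC[C@H]2C[C@@H]1C2(C)C | starting material
12 | bis(isopinocampheyl)borane, (lIpc)2BH (each group configured as in (1S,2S,3S,5R)-isopinocampheol) | B([C@H]1C[C@H]2C[C@@H]([C@@H]1C)C2(C)C)[C@H]1C[C@H]2C[C@@H]([C@@H]1C)C2(C)C | intermediate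
13 | acetaldehyde | CC=O | starting material
14 | [(E)-3-(5,5-dimethyl-1,3,2-dioxaborinan-2-yl)prop-2-enyl]bis(isopinocampheyl)borane | CC1(C)COB(OC1)/C=C/CB([C@H]1C[C@H]2C[C@@H]([C@@H]1C)C2(C)C)[C@H]1C[C@H]2C[C@@H]([C@@H]1C)C2(C)C | intermediate
15 | (2S,3R)-3-(5,5-dimethyl-1,3,2-dioxaborinan-2-yl)pent-4-en-2-yl bis(isopinocampheyl)borinate (B and O anti) | C[C@H](OB([C@H]1C[C@H]2C[C@@H]([C@@H]1C)C2(C)C)[C@H]1C[C@H]2C[C@@H]([C@@H]1C)C2(C)C)[C@@H](C=C)B1OCC(C)(C)CO1 | intermediate
16 | diol 17 carrying O-bis(isopinocampheyl)boryl at C5 and O-(5,5-dimethyl-1,3,2-dioxaborinan-2-yl) at C1 | C[C@H](OB([C@H]1C[C@H]2C[C@@H]([C@@H]1C)C2(C)C)[C@H]1C[C@H]2C[C@@H]([C@@H]1C)C2(C)C)/C=C/C[C@@H](OB1OCC(C)(C)CO1)c1coc(Cc2cnco2)n1 | intermediate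
17 | (1R,3E,5S)-1-[2-(1,3-oxazol-5-ylmethyl)-1,3-oxazol-4-yl]hex-3-ene-1,5-diol | O[C@H](C/C=C/[C@H](C)O)c1coc(Cc2cnco2)n1 | intermediate
18 | 13-methyltetradecanoic acid | CC(C)CCCCCCCCCCCC(=O)O | starting material
19 | 13-methyltetradecanoic pivalic anhydride | CC(C)CCCCCCCCCCCC(=O)OC(=O)C(C)(C)C | intermediate
20 | (1R,3E,5S)-5-hydroxy-1-[2-(1,3-oxazol-5-ylmethyl)-1,3-oxazol-4-yl]hex-3-en-1-yl 13-methyltetradecanoate | CC(C)CCCCCCCCCCCC(=O)O[C@H](C/C=C/[C@H](C)O)c1coc(Cc2cnco2)n1 | intermediate
21 | (1R)-2-{(2S,3S)-3-[(1S)-1-hydroxyethyl]oxiran-2-yl}-1-[2-(1,3-oxazol-5-ylmethyl)-1,3-oxazol-4-yl]ethyl 13-methyltetradecanoate | CC(C)CCCCCCCCCCCC(=O)O[C@H](C[C@@H]3O[C@H]3[C@H](C)O)c1coc(Cc2cnco2)n1 | intermediate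
22 | (1R)-1-[2-(1,3-oxazol-5-ylmethyl)-1,3-oxazol-4-yl]-2-{(2S,3S)-3-[(1S)-1-(phenylcarbamoyloxy)ethyl]oxiran-2-yl}ethyl 13-methyltetradecanoate | CC(C)CCCCCCCCCCCC(=O)O[C@H](C[C@@H]3O[C@H]3[C@H](C)OC(=O)Nc4ccccc4)c1coc(Cc2cnco2)n1 | intermediate
23 | (1R,3S)-3-hydroxy-3-[(4S,5S)-5-methyl-2-(phenylimino)-1,3-dioxolan-4-yl]-1-[2-(1,3-oxazol-5-ylmethyl)-1,3-oxazol-4-yl]propyl 13-methyltetradecanoate | CC(C)CCCCCCCCCCCC(=O)O[C@H](C[C@H](O)[C@@H]3OC(=Nc4ccccc4)O[C@H]3C)c1coc(Cc2cnco2)n1 | intermediate
24 | (1R,3S)-3-hydroxy-3-[(4S,5S)-5-methyl-2-oxo-1,3-dioxolan-4-yl]-1-[2-(1,3-oxazol-5-ylmethyl)-1,3-oxazol-4-yl]propyl 13-methyltetradecanoate | CC(C)CCCCCCCCCCCC(=O)O[C@H](C[C@H](O)[C@@H]3OC(=O)O[C@H]3C)c1coc(Cc2cnco2)n1 | intermediate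
25 | (1R,3S)-3-(tert-butyldimethylsilyloxy)-3-[(4R,5S)-5-methyl-2-oxo-1,3-dioxolan-4-yl]-1-[2-(1,3-oxazol-5-ylmethyl)-1,3-oxazol-4-yl]propyl 13-methyltetradecanoate | CC(C)CCCCCCCCCCCC(=O)O[C@H](C[C@H](O[Si](C)(C)C(C)(C)C)[C@@H]3OC(=O)O[C@H]3C)c1coc(Cc2cnco2)n1 | intermediate
26 | (1R,3S,4R,5S)-3-(tert-butyldimethylsilyloxy)-4,5-dihydroxy-1-[2-(1,3-oxazol-5-ylmethyl)-1,3-oxazol-4-yl]hexyl 13-methyltetradecanoate | CC(C)CCCCCCCCCCCC(=O)O[C@H](C[C@H](O[Si](C)(C)C(C)(C)C)[C@H](O)[C@H](C)O)c1coc(Cc2cnco2)n1 | intermediate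
27 | (1R,3S,4R,5S)-3,4,5-trihydroxy-1-[2-(1,3-oxazol-5-ylmethyl)-1,3-oxazol-4-yl]hexyl 13-methyltetradecanoate | CC(C)CCCCCCCCCCCC(=O)O[C@H](C[C@H](O)[C@H](O)[C@H](C)O)c1coc(Cc2cnco2)n1 | target

Total step count: 13. Longest linear sequence: 11 steps (1, 2, 3, 6, 7, 8, 9, 10, 11, 12, 13).

**Steps most likely to fail**

Step 7. Acyl transfer may not tell the two secondary hydroxyls apart, which would lead to acylation at C5 or at both sites.
- The fallback moves the discrimination from catalyst control to steric control with a temporary silyl group.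
- Setting out from 17, TBSCl/imidazole in CH2Cl2 at 0 °C should silylate the less hindered methyl carbinol first and give the C5 silyl ether F1.
- Steglich esterification of the remaining C1–OH with 18 (EDC, DMAP) would give the silylated ester F2.
- HF·pyridine would then free C5–OH, and the sequence comes back to the route at 20.

Step 12. Hydroxide may also attack the C1 ester, or silyl migration from C3 to C4 may open the way to an acyl shift.
- The fallback gives up chemoselective hydrolysis and installs the ester only after all base chemistry is done.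
- Setting out from 25, K2CO3 in MeOH would remove carbonate and ester on purpose and give the C3-silylated triol F3.
- The C4/C5 diol is the only pair able to form a small ring, so it would be closed with 2,2-dimethoxypropane and pyridinium p-toluenesulfonate to the acetonide alcohol F4.
- The lone C1–OH would be esterified with 18 (EDC, DMAP) to the fully protected ester F5.
- Aqueous HF in MeCN would remove silyl ether and acetonide together, and the sequence comes back to the route at 27.

Step 6. Three things could go wrong: coordination of the oxazole nitrogens to boron may slow the second allylboration, residual acetaldehyde or allylborane may cross over, or the second chair may lose its equatorial preference and erode the E/anti outcome.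
- The fallback builds the same diol from two separately made carbinols joined at the alkene.
- Setting out from 6, Brown allylboration with B-allylbis(isopinocampheyl)borane of the (−)-alpha-pinene series (Et2O, −78 °C, buffered H2O2 work-up) should give the (R)-homoallylic alcohol F6.
- E-selective olefin cross-metathesis of F6 with an excess of purchased (S)-but-3-en-2-ol (second-generation Hoveyda–Grubbs catalyst, CH2Cl2, 40 °C) would follow, and the sequence comes back to the route at 17.

**Further compounds**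
F1 | step 7 | (1R,3E,5S)-5-(tert-butyldimethylsilyloxy)-1-[2-(1,3-oxazol-5-ylmethyl)-1,3-oxazol-4-yl]hex-3-en-1-ol | O[C@H](C/C=C/[C@H](C)O[Si](C)(C)C(C)(C)C)c1coc(Cc2cnco2)n1
F2 | step 7 | (1R,3E,5S)-5-(tert-butyldimethylsilyloxy)-1-[2-(1,3-oxazol-5-ylmethyl)-1,3-oxazol-4-yl]hex-3-en-1-yl 13-methyltetradecanoate | CC(C)CCCCCCCCCCCC(=O)O[C@H](C/C=C/[C@H](C)O[Si](C)(C)C(C)(C)C)c1coc(Cc2cnco2)n1
F3 | step 12 | (1R,3S,4R,5S)-3-(tert-butyldimethylsilyloxy)-1-[2-(1,3-oxazol-5-ylmethyl)-1,3-oxazol-4-yl]hexane-1,4,5-triol | O[C@H](C[C@H](O[Si](C)(C)C(C)(C)C)[C@H](O)[C@H](C)O)c1coc(Cc2cnco2)n1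
F4 | step 12 | (1R,3S)-3-(tert-butyldimethylsilyloxy)-1-[2-(1,3-oxazol-5-ylmethyl)-1,3-oxazol-4-yl]-3-[(4R,5S)-2,2,5-trimethyl-1,3-dioxolan-4-yl]propan-1-ol | O[C@H](C[C@H](O[Si](C)(C)C(C)(C)C)[C@@H]3OC(C)(C)O[C@H]3C)c1coc(Cc2cnco2)n1
F5 | step 12 | (1R,3S)-3-(tert-butyldimethylsilyloxy)-1-[2-(1,3-oxazol-5-ylmethyl)-1,3-oxazol-4-yl]-3-[(4R,5S)-2,2,5-trimethyl-1,3-dioxolan-4-yl]propyl 13-methyltetradecanoate | CC(C)CCCCCCCCCCCC(=O)O[C@H](C[C@H](O[Si](C)(C)C(C)(C)C)[C@@H]3OC(C)(C)O[C@H]3C)c1coc(Cc2cnco2)n1
F6 | step 6 | (1R)-1-[2-(1,3-oxazol-5-ylmethyl)-1,3-oxazol-4-yl]but-3-en-1-ol | O[C@H](CC=C)c1coc(Cc2cnco2)n1
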